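**Retrosynthetic overview**
1. Target 30 comes from its C3′ silyl ether 28 by desilylation and oxidation. The whole bicyclic enol ketal of 28 is made in one operation from the acyclic β-hydroxy ketone 24 and triethyl orthopropionate.
2. Enabling feature: C1 carries O2 and O9. Without the C1–C8 bond it is the orthoester-level C2 of the 4H-1,3-dioxin ring A (O2–C3=C4–C5–O9–C1) and ionizes to a dioxocarbenium ion. C8 is the silicon-bearing carbon of a (Z)-vinylsilane on the C5 side chain, placed to close dihydropyran ring B (C1–C8=C7–C6–C5–O9).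
3. Ring order: ring A first (C5–O9–C1 and C1–O2 from the C5 hydroxyl, the orthoester and the C3 carbonyl), then ring B by C1–C8 bond formation. The C1 configuration follows from C5.
4. 24 comes from a syn aldol (C4–C5) of ethyl ketone 14 with aldehyde 22. 14 comes from (E)-2-methylpent-2-enal by Evans alkylation and Evans aldol. 22 comes from the Roche ester by (Z)-iodo-olefination and silylation.

Key step: step 17

Locants: core atoms C1–O9 of the 2,9-dioxabicyclo[3.3.1]nona-3,7-diene and chain atoms C1′–C9′ of the non-6-en-3-one are used for all intermediates.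
Assumption: the (Z)-enolate made with (+)-Ipc2BOTf (from (−)-α-pinene) attacks the Re face of the aldehyde, as is usual for ethyl ketones; compounds 1, 4, 9, 15 and triethyl orthopropionate are taken as commercial.

**Step 1**
Reactants: 1 (E)-2-methylpent-2-enal
Product: 2 (E)-2-methylpent-2-en-1-ol
Conditions: NaBH4, CeCl3·7H2O, MeOH, 0 °C
Reagents that add atoms: none
Why: Luche reduction delivers hydride 1,2 to the enal and leaves the (E)-alkene untouched.

**Step 2**
Reactants: 2 (E)-2-methylpent-2-en-1-ol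
Product: 3 (E)-1-bromo-2-methylpent-2-ene
Conditions: PBr3, Et2O, 0 °C
Reagents that add atoms: phosphorus tribromide, BrP(Br)Br
Why: SN2-type bromination of the primary allylic alcohol at low temperature should avoid allylic transposition.

**Step 3**
Reactants: 4 (S)-4-benzyl-3-propanoyl-1,3-oxazolidin-2-one; 3 (E)-1-bromo-2-methylpent-2-ene
Product: 6 (S)-4-benzyl-3-[(2R,4E)-2,4-dimethylhept-4-enoyl]-1,3-oxazolidin-2-one, via sodium enolate 5 (not isolated)
Conditions: NaN(SiMe3)2, THF, −78 °C; then 3, −78 to −40 °C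
Reagents that add atoms: none
Why: Evans asymmetric alkylation: the chelated (Z)-enolate is alkylated on the face opposite the benzyl group, which sets C4′ (2R in 6).

**Step 4**
Reactants: 6 (S)-4-benzyl-3-[(2R,4E)-2,4-dimethylhept-4-enoyl]-1,3-oxazolidin-2-one
Product: 7 (2R,4E)-2,4-dimethylhept-4-en-1-ol
Conditions: LiBH4, MeOH (1 equiv), Et2O, 0 °C
Reagents that add atoms: none
Why: Reductive cleavage of the imide releases the primary alcohol without touching the stereocenter or the alkene.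

**Step 5**
Reactants: 7 (2R,4E)-2,4-dimethylhept-4-en-1-ol
Product: 8 (2R,4E)-2,4-dimethylhept-4-enal
Conditions: Dess–Martin periodinane, NaHCO3, CH2Cl2, 0 °C to rt
Reagents that add atoms: none
Why: Buffered Dess–Martin oxidation should give the α-chiral aldehyde without epimerization.

**Step 6**
Reactants: 9 (R)-4-benzyl-3-propanoyl-1,3-oxazolidin-2-one; 8 (2R,4E)-2,4-dimethylhept-4-enal
Product: 11 (R)-4-benzyl-3-[(2R,3S,4R,6E)-3-hydroxy-2,4,6-trimethylnon-6-enoyl]-1,3-oxazolidin-2-one, via boron enolate 10 (not isolated)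
Conditions: n-Bu2BOTf, Et3N, CH2Cl2, −78 to 0 °C; 8, −78 to 0 °C; H2O2, MeOH, pH 7 buffer
Reagents that add atoms: none
Why: Evans syn aldol: the dibutylboron (Z)-enolate reacts through a chair Zimmerman–Traxler transition state under auxiliary control and sets C2′ (R in 11) and the temporary carbinol C3′ (S).

**Step 7**
Reactants: 11 (R)-4-benzyl-3-[(2R,3S,4R,6E)-3-hydroxy-2,4,6-trimethylnon-6-enoyl]-1,3-oxazolidin-2-one
Product: 12 (2R,3S,4R,6E)-3-hydroxy-N-methoxy-N,2,4,6-tetramethylnon-6-enamide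
Conditions: MeNH(OMe)·HCl, AlMe3, CH2Cl2, −20 to 0 °C; aq. potassium sodium tartrate
Reagents that add atoms: N,O-dimethylhydroxylamine hydrochloride, CNOC.Cl
Why: Weinreb transamidation by the aluminium amide, assisted by the free β-hydroxyl, removes the auxiliary.

**Step 8**
Reactants: 12 (2R,3S,4R,6E)-3-hydroxy-N-methoxy-N,2,4,6-tetramethylnon-6-enamide
Product: 13 (2R,3S,4R,6E)-3-[(tert-butyldimethylsilyl)oxy]-N-methoxy-N,2,4,6-tetramethylnon-6-enamide
Conditions: t-BuMe2SiOTf, 2,6-lutidine, CH2Cl2, −78 to 0 °C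
Reagents that add atoms: tert-butyldimethylsilyl trifluoromethanesulfonate, CC(C)(C)[Si](C)(C)OS(=O)(=O)C(F)(F)F
Why: Silylation with the silyl triflate keeps C3′ at the alcohol level, so that no epimerizable 1,3-diketone exists before ring A is formed.

**Step 9**
Reactants: 13 (2R,3S,4R,6E)-3-[(tert-butyldimethylsilyl)oxy]-N-methoxy-N,2,4,6-tetramethylnon-6-enamide
Product: 14 (4R,5S,6R,8E)-5-[(tert-butyldimethylsilyl)oxy]-4,6,8-trimethylundec-8-en-3-one
Conditions: EtMgBr, THF, 0 °C; aq. NH4Cl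
Reagents that add atoms: ethylmagnesium bromide, CC[Mg]Br
Why: Grignard addition to the Weinreb amide stops at the chelated tetrahedral intermediate and should give the ethyl ketone without epimerizing the α-center.

**Step 10**
Reactants: 15 methyl (R)-3-hydroxy-2-methylpropanoate
Product: 16 methyl (R)-3-[(tert-butyldimethylsilyl)oxy]-2-methylpropanoate
Conditions: t-BuMe2SiCl, imidazole, CH2Cl2, 0 °C to rt
Reagents that add atoms: tert-butyldimethylsilyl chloride, CC(C)(C)[Si](C)(C)Cl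
Why: Standard silylation of the primary alcohol.

**Step 11**
Reactants: 16 methyl (R)-3-[(tert-butyldimethylsilyl)oxy]-2-methylpropanoate
Product: 17 (R)-3-[(tert-butyldimethylsilyl)oxy]-2-methylpropanal
Conditions: i-Bu2AlH (1.1 equiv), CH2Cl2, −78 °C; aq. potassium sodium tartrate
Reagents that add atoms: none
Why: Partial ester reduction: the tetrahedral aluminate is stable at −78 °C and collapses to the aldehyde only on work-up.

**Step 12**
Reactants: 17 (R)-3-[(tert-butyldimethylsilyl)oxy]-2-methylpropanal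
Product: 18 tert-butyl{[(2S,3Z)-4-iodo-2-methylpent-3-en-1-yl]oxy}dimethylsilane
Conditions: EtPPh3I, n-BuLi, THF; I2, −78 °C; NaN(SiMe3)2, −20 °C; 17, −78 °C
Reagents that add atoms: ethyltriphenylphosphonium iodide, CC[P+](c1ccccc1)(c1ccccc1)c1ccccc1.[I-]; iodine, II
Why: Stork–Zhao-type Wittig olefination with the α-iodo ylide should give the (Z)-2-iodoalkene (iodine cis to the chain) under the kinetic control typical of unstabilized ylides.

**Step 13**
Reactants: 18 tert-butyl{[(2S,3Z)-4-iodo-2-methylpent-3-en-1-yl]oxy}dimethylsilane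
Product: 20 tert-butyldimethyl{[(2S,3Z)-2-methyl-4-(trimethylsilyl)pent-3-en-1-yl]oxy}silane, via vinyllithium 19 (not isolated)
Conditions: t-BuLi (2.1 equiv), Et2O, −78 °C; Me3SiCl, −78 to 0 °C
Reagents that add atoms: chlorotrimethylsilane, C[Si](C)(C)Cl
Why: Iodine–lithium exchange and silylation both proceed with retention, which places silicon cis to C6 as the ring closure requires.

**Step 14**
Reactants: 20 tert-butyldimethyl{[(2S,3Z)-2-methyl-4-(trimethylsilyl)pent-3-en-1-yl]oxy}silane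
Product: 21 (2S,3Z)-2-methyl-4-(trimethylsilyl)pent-3-en-1-ol
Conditions: camphorsulfonic acid (cat.), MeOH/CH2Cl2, 0 °C
Reagents that add atoms: none
Why: Acid-catalysed methanolysis removes the primary silyl ether; the vinylsilane should be stable to these mild conditions.

**Step 15**
Reactants: 21 (2S,3Z)-2-methyl-4-(trimethylsilyl)pent-3-en-1-ol
Product: 22 (2S,3Z)-2-methyl-4-(trimethylsilyl)pent-3-enal
Conditions: Dess–Martin periodinane, NaHCO3, CH2Cl2, 0 °C; used at once
Reagents that add atoms: none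
Why: Buffered Dess–Martin oxidation; allylic strain from the cis silyl group holds the α-C–H in the alkene plane, so the β,γ-unsaturated aldehyde should not be unusually prone to epimerization or conjugation.

**Step 16**
Reactants: 14 (4R,5S,6R,8E)-5-[(tert-butyldimethylsilyl)oxy]-4,6,8-trimethylundec-8-en-3-one; 22 (2S,3Z)-2-methyl-4-(trimethylsilyl)pent-3-enal
Product: 24 (2Z,4S,5S,6R,8R,9S,10R,12E)-9-[(tert-butyldimethylsilyl)oxy]-5-hydroxy-4,6,8,10,12-pentamethyl-2-(trimethylsilyl)pentadeca-2,12-dien-7-one, via boron enolate 23 (not isolated)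
Conditions: (+)-Ipc2BOTf, i-Pr2NEt, CH2Cl2, −78 °C; 22, −78 to −20 °C; H2O2, MeOH, pH 7 buffer, 0 °C
Reagents that add atoms: none
Why: Paterson boron aldol: the (Z)-enol diisopinocampheylborinate reacts through a chair Zimmerman–Traxler transition state to give the 4,5-syn adduct, and Re-face attack on 22 (5S; C4, later erased, follows as R) is expected because the reagent, the anti-Felkin preference of (Z)-enolates with α-methyl aldehydes and the syn–anti preference of (Z)-boron enolates of α-methyl ketones all point the same way.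

**Step 17**
Reactants: 24 (2Z,4S,5S,6R,8R,9S,10R,12E)-9-[(tert-butyldimethylsilyl)oxy]-5-hydroxy-4,6,8,10,12-pentamethyl-2-(trimethylsilyl)pentadeca-2,12-dien-7-one
Product: 28 tert-butyl{[(2R,3S,4R,6E)-2-[(1S,5S,6S)-1-ethyl-4,6,8-trimethyl-2,9-dioxabicyclo[3.3.1]nona-3,7-dien-3-yl]-4,6-dimethylnon-6-en-3-yl]oxy}dimethylsilane, via mixed orthoester 25 (not isolated), via cyclic orthoester 26 (not isolated), via dioxinylium triflate 27 (not isolated)
Conditions: EtC(OEt)3 (1.5 equiv), pyridinium p-toluenesulfonate (cat.), 4 Å MS, CH2Cl2, rt; then 2,6-di-tert-butyl-4-methylpyridine (3 equiv), Me3SiOTf (2.5 equiv), −78 to −20 °C; Et3N quench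
Reagents that add atoms: triethyl orthopropionate, CCC(OCC)(OCC)OCC
Why: Proposed new method: orthoester exchange at the C5 hydroxyl gives 25, Me3SiOTf ionizes it to a dialkoxycarbenium ion, the C3 carbonyl oxygen adds to it (ring A, 6-exo with respect to the C1=O+Et bond) and loss of H4 gives 26, whose second ionization gives dioxinylium ion 27; the (Z)-vinylsilane then attacks C1 with its silicon-bearing carbon C8 and the β-silyl cation loses Me3Si+, which forms the C1–C8 bond and closes ring B in the 6-endo mode with respect to the vinylsilane (both alkene carbons in the ring, geometry retained). The closest known reactions are the acetal-initiated, vinylsilane-terminated cyclization of (Z)-vinylsilanes to 3,6-dihydro-2H-pyrans (silyl-Prins type) and the trapping of orthoester-derived dialkoxycarbenium ions by allylsilanes; what is new is a vinylsilane as terminator for a dioxocarbenium ion, which is made reasonable by the six-membered transition state, by the axial preference of the C5 side chain next to the C4 methyl and by O2 being a weakly donating enol oxygen. C1 is the only new stereocenter and is fixed by C5, because O9 and the C6–C7=C8 arm both start from C5 and the bridged ketal can close in one configuration only. The step needs ipso attack at C8 instead of C7 (β-silyl stabilization of positive charge at C7, six- against five-membered ring), an endocyclic C3=C4 instead of an exocyclic C3=C2′ enol ether (the syn C4/C5 relationship of 24 places H4 axial to the cationic C3 while allylic strain keeps H2′ in the nodal plane, so C2′ is not epimerized) and survival of the vinylsilane and silyl ether (proton-free medium through the hindered pyridine, low temperature). If the vinylsilane captures the first, acyclic cation before the carbonyl oxygen does, the 2-ethoxydihydropyran so formed re-ionizes and O2 closes ring A to give the same 28.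

**Step 18**
Reactants: 28 tert-butyl{[(2R,3S,4R,6E)-2-[(1S,5S,6S)-1-ethyl-4,6,8-trimethyl-2,9-dioxabicyclo[3.3.1]nona-3,7-dien-3-yl]-4,6-dimethylnon-6-en-3-yl]oxy}dimethylsilane
Product: 29 (2R,3S,4R,6E)-2-[(1S,5S,6S)-1-ethyl-4,6,8-trimethyl-2,9-dioxabicyclo[3.3.1]nona-3,7-dien-3-yl]-4,6-dimethylnon-6-en-3-ol
Conditions: Bu4NF, THF, 0 to 40 °C
Reagents that add atoms: none
Why: Fluoride cleavage of the silyl ether; the enol ketal core is stable to base and no carbonyl is present that could allow retro-aldol cleavage.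

**Step 19**
Reactants: 29 (2R,3S,4R,6E)-2-[(1S,5S,6S)-1-ethyl-4,6,8-trimethyl-2,9-dioxabicyclo[3.3.1]nona-3,7-dien-3-yl]-4,6-dimethylnon-6-en-3-ol
Product: 30 (2S,4R,6E)-2-[(1S,5S,6S)-1-ethyl-4,6,8-trimethyl-2,9-dioxabicyclo[3.3.1]nona-3,7-dien-3-yl]-4,6-dimethylnon-6-en-3-one
Conditions: Dess–Martin periodinane, NaHCO3, CH2Cl2, 0 °C
Reagents that add atoms: none
Why: Buffered Dess–Martin oxidation of the C3′ alcohol; neutral conditions should protect the acid-labile enol ketal and the C2′ center, which is now flanked by the ketone and the enol ether.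

**Compound list**
1 | (E)-2-methylpent-2-enal | CC/C=C(\C)C=O | starting material
2 | (E)-2-methylpent-2-en-1-ol | CC/C=C(\C)CO | intermediate
3 | (E)-1-bromo-2-methylpent-2-ene | CC/C=C(\C)CBr | intermediate
4 | (S)-4-benzyl-3-propanoyl-1,3-oxazolidin-2-one | CCC(=O)N1[C@@H](Cc2ccccc2)COC1=O | starting material
5 | sodium (Z)-enolate of 4 | C/C=C(\[O-])N1[C@@H](Cc2ccccc2)COC1=O.[Na+] | intermediate
6 | (S)-4-benzyl-3-[(2R,4E)-2,4-dimethylhept-4-enoyl]-1,3-oxazolidin-2-one | CC/C=C(\C)C[C@@H](C)C(=O)N1[C@@H](Cc2ccccc2)COC1=O | intermediate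
7 | (2R,4E)-2,4-dimethylhept-4-en-1-ol | CC/C=C(\C)C[C@@H](C)CO | intermediate
8 | (2R,4E)-2,4-dimethylhept-4-enal | CC/C=C(\C)C[C@@H](C)C=O | intermediate
9 | (R)-4-benzyl-3-propanoyl-1,3-oxazolidin-2-one | CCC(=O)N1[C@H](Cc2ccccc2)COC1=O | starting material
10 | di-n-butylboron (Z)-enolate of 9 | C/C=C(\OB(CCCC)CCCC)N1[C@H](Cc2ccccc2)COC1=O | intermediate
11 | (R)-4-benzyl-3-[(2R,3S,4R,6E)-3-hydroxy-2,4,6-trimethylnon-6-enoyl]-1,3-oxazolidin-2-one | CC/C=C(\C)C[C@@H](C)[C@H](O)[C@@H](C)C(=O)N1[C@H](Cc2ccccc2)COC1=O | intermediate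
12 | (2R,3S,4R,6E)-3-hydroxy-N-methoxy-N,2,4,6-tetramethylnon-6-enamide | CC/C=C(\C)C[C@@H](C)[C@H](O)[C@@H](C)C(=O)N(C)OC | intermediate
13 | (2R,3S,4R,6E)-3-[(tert-butyldimethylsilyl)oxy]-N-methoxy-N,2,4,6-tetramethylnon-6-enamide | CC/C=C(\C)C[C@@H](C)[C@H](O[Si](C)(C)C(C)(C)C)[C@@H](C)C(=O)N(C)OC | intermediate
14 | (4R,5S,6R,8E)-5-[(tert-butyldimethylsilyl)oxy]-4,6,8-trimethylundec-8-en-3-one | CC/C=C(\C)C[C@@H](C)[C@H](O[Si](C)(C)C(C)(C)C)[C@@H](C)C(=O)CC | intermediate
15 | methyl (R)-3-hydroxy-2-methylpropanoate | COC(=O)[C@H](C)CO | starting material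
16 | methyl (R)-3-[(tert-butyldimethylsilyl)oxy]-2-methylpropanoate | COC(=O)[C@H](C)CO[Si](C)(C)C(C)(C)C | intermediate
17 | (R)-3-[(tert-butyldimethylsilyl)oxy]-2-methylpropanal | O=C[C@H](C)CO[Si](C)(C)C(C)(C)C | intermediate
18 | tert-butyl{[(2S,3Z)-4-iodo-2-methylpent-3-en-1-yl]oxy}dimethylsilane | C/C(I)=C/[C@H](C)CO[Si](C)(C)C(C)(C)C | intermediate
19 | (Z)-vinyllithium from 18 (lithium cis to C6) | C/C([Li])=C/[C@H](C)CO[Si](C)(C)C(C)(C)C | intermediate
20 | tert-butyldimethyl{[(2S,3Z)-2-methyl-4-(trimethylsilyl)pent-3-en-1-yl]oxy}silane | C/C([Si](C)(C)C)=C/[C@H](C)CO[Si](C)(C)C(C)(C)C | intermediate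
21 | (2S,3Z)-2-methyl-4-(trimethylsilyl)pent-3-en-1-ol | C/C([Si](C)(C)C)=C/[C@H](C)CO | intermediate
22 | (2S,3Z)-2-methyl-4-(trimethylsilyl)pent-3-enal | C/C([Si](C)(C)C)=C/[C@H](C)C=O | intermediate
23 | (Z)-enol diisopinocampheylborinate of 14 | C/C=C(\OB([C@H]1C[C@H]2C[C@@H]([C@@H]1C)C2(C)C)[C@H]1C[C@H]2C[C@@H]([C@@H]1C)C2(C)C)[C@H](C)[C@@H](O[Si](C)(C)C(C)(C)C)[C@H](C)C/C(C)=C/CC | intermediate
24 | (2Z,4S,5S,6R,8R,9S,10R,12E)-9-[(tert-butyldimethylsilyl)oxy]-5-hydroxy-4,6,8,10,12-pentamethyl-2-(trimethylsilyl)pentadeca-2,12-dien-7-one | C/C([Si](C)(C)C)=C/[C@H](C)[C@H](O)[C@@H](C)C(=O)[C@H](C)[C@@H](O[Si](C)(C)C(C)(C)C)[C@H](C)C/C(C)=C/CC | intermediate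
25 | mixed orthoester of 24: (2Z,4S,5S,6R,8R,9S,10R,12E)-9-[(tert-butyldimethylsilyl)oxy]-5-(1,1-diethoxypropoxy)-4,6,8,10,12-pentamethyl-2-(trimethylsilyl)pentadeca-2,12-dien-7-one | C/C([Si](C)(C)C)=C/[C@H](C)[C@H](OC(CC)(OCC)OCC)[C@@H](C)C(=O)[C@H](C)[C@@H](O[Si](C)(C)C(C)(C)C)[C@H](C)C/C(C)=C/CC | intermediate
26 | cyclic orthoester of ring A: tert-butyl{[(2R,3S,4R,6E)-2-{(4S)-2-ethoxy-2-ethyl-5-methyl-4-[(2S,3Z)-4-(trimethylsilyl)pent-3-en-2-yl]-4H-1,3-dioxin-6-yl}-4,6-dimethylnon-6-en-3-yl]oxy}dimethylsilane (both epimers at the orthoester carbon) | C/C([Si](C)(C)C)=C/[C@H](C)[C@@H]1OC(CC)(OCC)OC(=C1C)[C@H](C)[C@@H](O[Si](C)(C)C(C)(C)C)[C@H](C)C/C(C)=C/CC | intermediate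
27 | (4S)-2-ethyl-5-methyl-4-[(2S,3Z)-4-(trimethylsilyl)pent-3-en-2-yl]-6-[(2R,3S,4R,6E)-3-(tert-butyldimethylsilyloxy)-4,6-dimethylnon-6-en-2-yl]-4H-1,3-dioxin-2-ylium trifluoromethanesulfonate | C/C([Si](C)(C)C)=C/[C@H](C)[C@@H]1O[C+](CC)OC(=C1C)[C@H](C)[C@@H](O[Si](C)(C)C(C)(C)C)[C@H](C)C/C(C)=C/CC.[O-]S(=O)(=O)C(F)(F)F | intermediate
28 | tert-butyl{[(2R,3S,4R,6E)-2-[(1S,5S,6S)-1-ethyl-4,6,8-trimethyl-2,9-dioxabicyclo[3.3.1]nona-3,7-dien-3-yl]-4,6-dimethylnon-6-en-3-yl]oxy}dimethylsilane | CC/C=C(\C)C[C@@H](C)[C@H](O[Si](C)(C)C(C)(C)C)[C@@H](C)C1=C(C)[C@H]2O[C@@](CC)(O1)C(C)=C[C@@H]2C | intermediate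
29 | (2R,3S,4R,6E)-2-[(1S,5S,6S)-1-ethyl-4,6,8-trimethyl-2,9-dioxabicyclo[3.3.1]nona-3,7-dien-3-yl]-4,6-dimethylnon-6-en-3-ol | CC/C=C(\C)C[C@@H](C)[C@H](O)[C@@H](C)C1=C(C)[C@H]2O[C@@](CC)(O1)C(C)=C[C@@H]2C | intermediate
30 | (2S,4R,6E)-2-[(1S,5S,6S)-1-ethyl-4,6,8-trimethyl-2,9-dioxabicyclo[3.3.1]nona-3,7-dien-3-yl]-4,6-dimethylnon-6-en-3-one (CNP0232650.2) | CC/C=C(\C)C[C@@H](C)C(=O)[C@@H](C)C1=C(C)[C@H]2O[C@@](CC)(O1)C(C)=C[C@@H]2C | target

**Step count and risks**
Total step count: 19. Longest linear sequence: 13 steps (steps 1–9 and 16–19).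

Step 17 (proposed new method). What may go wrong: dealkylative collapse of the dialkoxycarbenium ion to the C5 propionate, protodesilylation of the vinylsilane or β-elimination across C4–C5 before the C1–C8 bond forms, and proton loss towards C2′ instead of C4. The fallback uses known chemistry only; it sets out from 18 and comes back at 28. Camphorsulfonic acid in MeOH removes the primary silyl ether of 18 to give (2S,3Z)-4-iodo-2-methylpent-3-en-1-ol F1. Buffered Dess–Martin oxidation gives (2S,3Z)-4-iodo-2-methylpent-3-enal F2. The aldol of step 16 with 14 gives the iodo hydroxy ketone (2Z,4S,5S,6R,8R,9S,10R,12E)-9-[(tert-butyldimethylsilyl)oxy]-5-hydroxy-2-iodo-4,6,8,10,12-pentamethylpentadeca-2,12-dien-7-one F3. Nozaki–Hiyama–Kishi coupling of F3 with propanal (CrCl2, cat. NiCl2, DMSO) forms the C1–C8 bond intermolecularly and gives the allylic alcohol (4Z,6S,7S,8R,10R,11S,12R,14E)-11-[(tert-butyldimethylsilyl)oxy]-3,7-dihydroxy-4,6,8,10,12,14-hexamethylheptadeca-4,14-dien-9-one F4 as both C3 epimers; the ketone should be left alone because the organochromium reagent adds to aldehydes much faster. MnO2 oxidizes only the allylic alcohol, and the (Z)-enone is closed at once by the C5 hydroxyl to the lactol (2R,4R,5S,6R,8E)-5-[(tert-butyldimethylsilyl)oxy]-2-[(2S,3S)-6-ethyl-6-hydroxy-3,5-dimethyl-3,6-dihydro-2H-pyran-2-yl]-4,6,8-trimethylundec-8-en-3-one F5. Pyridinium p-toluenesulfonate with 4 Å MS in CH2Cl2 then condenses the lactol with the C3 ketone (ionization, attack of the carbonyl oxygen, loss of H4) to give 28; here both rings close by C–O bond formation.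

Step 16. What may go wrong: poor facial selectivity at C5, because the intrinsic bias of the α-chiral enolate of 14 under titanium or (E)-boron conditions favours the opposite C5 configuration and the (Z)-boron preference may be weak for a silyloxy ketone. The fallback builds the C3–C5 unit first under auxiliary-type control; it sets out from 22 (with 8 as partner) and comes back at 28. Anti aldol of (R)-2-(benzoyloxy)pentan-3-one ((c-Hex)2BCl, Me2NEt) with 22 gives (2R,4S,5S,6S,7Z)-5-hydroxy-4,6-dimethyl-3-oxo-8-(trimethylsilyl)non-7-en-2-yl benzoate F6. Et3SiOTf and 2,6-lutidine give its triethylsilyl ether (2R,4S,5S,6S,7Z)-4,6-dimethyl-3-oxo-5-[(triethylsilyl)oxy]-8-(trimethylsilyl)non-7-en-2-yl benzoate F7. SmI2 in THF/MeOH removes the benzoate to give the ethyl ketone (4S,5S,6S,7Z)-4,6-dimethyl-5-[(triethylsilyl)oxy]-8-(trimethylsilyl)non-7-en-3-one F8. Its TiCl4/i-Pr2NEt enolate adds to 8 in a syn aldol in which the C4 methyl directs the new C2′ methyl syn to itself, giving (2Z,4S,5S,6S,8R,9S,10R,12E)-9-hydroxy-4,6,8,10,12-pentamethyl-5-[(triethylsilyl)oxy]-2-(trimethylsilyl)pentadeca-2,12-dien-7-one F9. t-BuMe2SiOTf gives (2Z,4S,5S,6S,8R,9S,10R,12E)-9-[(tert-butyldimethylsilyl)oxy]-4,6,8,10,12-pentamethyl-5-[(triethylsilyl)oxy]-2-(trimethylsilyl)pentadeca-2,12-dien-7-one F10. Pyridinium p-toluenesulfonate in MeOH removes the triethylsilyl group selectively to give (2Z,4S,5S,6S,8R,9S,10R,12E)-9-[(tert-butyldimethylsilyl)oxy]-5-hydroxy-4,6,8,10,12-pentamethyl-2-(trimethylsilyl)pentadeca-2,12-dien-7-one F11, the C4 epimer of 24. Since C4 becomes sp2 in step 17, F11 is taken through the conditions of step 17 and meets the route at 28.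

Step 12. What may go wrong: low conversion and erosion of the Z-selectivity in the iodo-olefination, and partial epimerization of aldehyde 17 by the basic ylide. The fallback makes the vinylsilane from an alkyne; it sets out from 17 and comes back at 20. Corey–Fuchs olefination (CBr4, PPh3) gives (S)-tert-butyl[(4,4-dibromo-2-methylbut-3-en-1-yl)oxy]dimethylsilane F12. n-BuLi followed by Me3SiCl gives (S)-tert-butyldimethyl{[2-methyl-4-(trimethylsilyl)but-3-yn-1-yl]oxy}silane F13. Cis-hydroalumination (i-Bu2AlH, N-methylpyrrolidine, heptane; aluminium on the silyl-bearing carbon), ate-complex formation with MeLi and methylation with MeI, which replaces aluminium with retention, then give 20.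

**Further compounds**
F1 | step 17 | (2S,3Z)-4-iodo-2-methylpent-3-en-1-ol | C/C(I)=C/[C@H](C)CO
F2 | step 17 | (2S,3Z)-4-iodo-2-methylpent-3-enal | C/C(I)=C/[C@H](C)C=O
F3 | step 17 | (2Z,4S,5S,6R,8R,9S,10R,12E)-9-[(tert-butyldimethylsilyl)oxy]-5-hydroxy-2-iodo-4,6,8,10,12-pentamethylpentadeca-2,12-dien-7-one | C/C(I)=C/[C@H](C)[C@H](O)[C@@H](C)C(=O)[C@H](C)[C@@H](O[Si](C)(C)C(C)(C)C)[C@H](C)C/C(C)=C/CC
F4 | step 17 | (4Z,6S,7S,8R,10R,11S,12R,14E)-11-[(tert-butyldimethylsilyl)oxy]-3,7-dihydroxy-4,6,8,10,12,14-hexamethylheptadeca-4,14-dien-9-one (both C3 epimers) | CCC(O)/C(C)=C\[C@H](C)[C@H](O)[C@@H](C)C(=O)[C@H](C)[C@@H](O[Si](C)(C)C(C)(C)C)[C@H](C)C/C(C)=C/CC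
F5 | step 17 | (2R,4R,5S,6R,8E)-5-[(tert-butyldimethylsilyl)oxy]-2-[(2S,3S)-6-ethyl-6-hydroxy-3,5-dimethyl-3,6-dihydro-2H-pyran-2-yl]-4,6,8-trimethylundec-8-en-3-one (both anomers) | CCC1(O)O[C@H]([C@@H](C)C(=O)[C@H](C)[C@@H](O[Si](C)(C)C(C)(C)C)[C@H](C)C/C(C)=C/CC)[C@@H](C)C=C1C
F6 | step 16 | (2R,4S,5S,6S,7Z)-5-hydroxy-4,6-dimethyl-3-oxo-8-(trimethylsilyl)non-7-en-2-yl benzoate | C/C([Si](C)(C)C)=C/[C@H](C)[C@H](O)[C@H](C)C(=O)[C@@H](C)OC(=O)c1ccccc1
F7 | step 16 | (2R,4S,5S,6S,7Z)-4,6-dimethyl-3-oxo-5-[(triethylsilyl)oxy]-8-(trimethylsilyl)non-7-en-2-yl benzoate | C/C([Si](C)(C)C)=C/[C@H](C)[C@H](O[Si](CC)(CC)CC)[C@H](C)C(=O)[C@@H](C)OC(=O)c1ccccc1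
F8 | step 16 | (4S,5S,6S,7Z)-4,6-dimethyl-5-[(triethylsilyl)oxy]-8-(trimethylsilyl)non-7-en-3-one | C/C([Si](C)(C)C)=C/[C@H](C)[C@H](O[Si](CC)(CC)CC)[C@H](C)C(=O)CC
F9 | step 16 | (2Z,4S,5S,6S,8R,9S,10R,12E)-9-hydroxy-4,6,8,10,12-pentamethyl-5-[(triethylsilyl)oxy]-2-(trimethylsilyl)pentadeca-2,12-dien-7-one | C/C([Si](C)(C)C)=C/[C@H](C)[C@H](O[Si](CC)(CC)CC)[C@H](C)C(=O)[C@H](C)[C@@H](O)[C@H](C)C/C(C)=C/CC
F10 | step 16 | (2Z,4S,5S,6S,8R,9S,10R,12E)-9-[(tert-butyldimethylsilyl)oxy]-4,6,8,10,12-pentamethyl-5-[(triethylsilyl)oxy]-2-(trimethylsilyl)pentadeca-2,12-dien-7-one | C/C([Si](C)(C)C)=C/[C@H](C)[C@H](O[Si](CC)(CC)CC)[C@H](C)C(=O)[C@H](C)[C@@H](O[Si](C)(C)C(C)(C)C)[C@H](C)C/C(C)=C/CC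
F11 | step 16 | (2Z,4S,5S,6S,8R,9S,10R,12E)-9-[(tert-butyldimethylsilyl)oxy]-5-hydroxy-4,6,8,10,12-pentamethyl-2-(trimethylsilyl)pentadeca-2,12-dien-7-one | C/C([Si](C)(C)C)=C/[C@H](C)[C@H](O)[C@H](C)C(=O)[C@H](C)[C@@H](O[Si](C)(C)C(C)(C)C)[C@H](C)C/C(C)=C/CC
F12 | step 12 | (S)-tert-butyl[(4,4-dibromo-2-methylbut-3-en-1-yl)oxy]dimethylsilane | BrC(Br)=C[C@H](C)CO[Si](C)(C)C(C)(C)C
F13 | step 12 | (S)-tert-butyldimethyl{[2-methyl-4-(trimethylsilyl)but-3-yn-1-yl]oxy}silane | C[Si](C)(C)C#C[C@H](C)CO[Si](C)(C)C(C)(C)C
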